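**Retrosynthetic overview**
- The pyran ring (O1, C2, C3, C4, C4a, C8a) is closed last by forming O1–C8a in one pot from a 2-alkenyl-6-methoxyphenol: oxidative dearomatisation to the methoxy-p-quinone, 6-endo oxa-Michael addition of the C2 tertiary hydroxyl, reoxidation.
- Enabling feature: the 6-OMe group makes C8=O a vinylogous ester, so C8a (β-carbon of the C5=O/C4a=C8a enone) is the most electrophilic ring CH, and the Z C3=C4 olefin holds the C2 hydroxyl over it. O1–C2 is never broken, so C2 enters with its configuration set.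
- C4–C4a comes from Suzuki coupling of a Z-vinyl iodide with (2-hydroxy-3-methoxyphenyl)boronic acid; C2 (S) comes from Sharpless epoxidation of a Z-allylic alcohol, epoxy chloride → alkynol fragmentation, iodination and diimide reduction.
- The side chain is joined to the carbocycle by B-alkyl Suzuki coupling of a vinylcyclohexene with (Z)-3-iodobut-2-en-1-ol.
- Ring order: cyclohexene first (enantioselective Diels–Alder of methacrolein with (E)-3-methylpenta-1,3-diene, both ring stereocentres), arene brought in next, quinone and pyran last.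

Key step: step 10

Assumption: the sense of induction of the oxazaborolidinium catalyst in step 1 is taken from the usual formyl C–H···O binding model for 2-substituted acroleins; if it proves opposite for this diene, the mirror-image catalyst is used and nothing else changes.

**Step 1**
Reactants: 1 methacrolein; 2 (3E)-3-methylpenta-1,3-diene
Product: 3 (1R,2S)-1,2,3-trimethylcyclohex-3-ene-1-carbaldehyde
Conditions: (R)-3,3-diphenyl-1-(2-methylphenyl)tetrahydro-1H,3H-pyrrolo[1,2-c][1,3,2]oxazaborole + HN(SO2CF3)2 (10 mol% each), CH2Cl2, −78 °C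
Reagents that add atoms: none
Why: Asymmetric Diels–Alder reaction catalysed by a protonated oxazaborolidine: the unsubstituted CH2 terminus of the diene (least hindered, largest HOMO coefficient) should bond to the enal β-carbon ("ortho" orientation, as with 1-vinylcyclohexene), the formyl-endo approach of the E diene places CHO cis to the C2 methyl (methyls trans), and the catalyst blocks one face of the boron-bound s-trans enal, which sets the absolute configuration at C1 and C2; any Z diene in commercial 2 cannot reach the s-cis form and is left behind.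

**Step 2**
Reactants: 3 (1R,2S)-1,2,3-trimethylcyclohex-3-ene-1-carbaldehyde
Product: 4 (5S,6S)-5-ethenyl-1,5,6-trimethylcyclohex-1-ene
Conditions: Ph3PCH3Br, KOtBu, THF, 0 °C → rt
Reagents that add atoms: methyltriphenylphosphonium bromide, C[P+](c1ccccc1)(c1ccccc1)c1ccccc1.[Br-]
Why: Wittig methylenation of a non-enolisable, α-quaternary aldehyde, so no stereocentre can be touched.

**Step 3**
Reactants: 5 but-2-yn-1-ol
Product: 6 (2Z)-3-iodobut-2-en-1-ol
Conditions: NaAlH2(OCH2CH2OMe)2 (Red-Al), THF, 0 °C → rt; then I2, −78 °C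
Reagents that add atoms: iodine, II
Why: Hydroxyl-directed trans-hydroalumination delivers H to C2 and Al to C3 through a cyclic alkoxyalanate, and iodinolysis of the C–Al bond with retention gives the Z iodide.

**Step 4**
Reactants: 4 (5S,6S)-5-ethenyl-1,5,6-trimethylcyclohex-1-ene; 6 (2Z)-3-iodobut-2-en-1-ol
Product: 8 (2Z)-3-methyl-5-[(1S,2R)-1,2,3-trimethylcyclohex-3-en-1-yl]pent-2-en-1-ol, via B-alkyl-9-BBN borane 7 (not isolated)
Conditions: 9-BBN, THF, rt; then 6, Pd(dppf)Cl2 (5 mol%), AsPh3, Cs2CO3, DMF–H2O, rt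
Reagents that add atoms: none
Why: Hydroboration with 9-BBN is anti-Markovnikov and selective for the monosubstituted vinyl group over the trisubstituted ring alkene, and the B-alkyl Suzuki–Miyaura coupling of 7 keeps the Z geometry of iodide 6.

**Step 5**
Reactants: 8 (2Z)-3-methyl-5-[(1S,2R)-1,2,3-trimethylcyclohex-3-en-1-yl]pent-2-en-1-ol
Product: 9 [(2R,3S)-3-methyl-3-{2-[(1S,2R)-1,2,3-trimethylcyclohex-3-en-1-yl]ethyl}oxiran-2-yl]methanol
Conditions: Ti(OiPr)4 (10 mol%), D-(−)-diethyl tartrate (12 mol%), t-BuOOH, 4 Å molecular sieves, CH2Cl2, −20 °C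
Reagents that add atoms: tert-butyl hydroperoxide, CC(C)(C)OO
Why: Sharpless asymmetric epoxidation under reagent control: D-(−)-tartrate is the antipode of the ligand that gives the (2S,3R)-epoxide from the Z alcohol nerol, so 8 should give the (2R,3S)-epoxide, whose C3 becomes C2 of the chromene, while the ring alkene has no directing hydroxyl and is not touched.

**Step 6**
Reactants: 9 [(2R,3S)-3-methyl-3-{2-[(1S,2R)-1,2,3-trimethylcyclohex-3-en-1-yl]ethyl}oxiran-2-yl]methanol
Product: 10 (2S,3S)-3-(chloromethyl)-2-methyl-2-{2-[(1S,2R)-1,2,3-trimethylcyclohex-3-en-1-yl]ethyl}oxirane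
Conditions: PPh3, CCl4, NaHCO3, reflux
Reagents that add atoms: carbon tetrachloride, ClC(Cl)(Cl)Cl
Why: Appel chlorination: SN2 displacement at the primary carbinol carbon under buffered neutral conditions leaves both epoxide carbons untouched (the descriptor of the CH carbon changes only because Cl raises the priority of CH2Cl).

**Step 7**
Reactants: 10 (2S,3S)-3-(chloromethyl)-2-methyl-2-{2-[(1S,2R)-1,2,3-trimethylcyclohex-3-en-1-yl]ethyl}oxirane
Product: 12 (3S)-1-iodo-3-methyl-5-[(1S,2R)-1,2,3-trimethylcyclohex-3-en-1-yl]pent-1-yn-3-ol, via dilithium alkynide alkoxide 11 (not isolated)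
Conditions: n-BuLi (3.1 equiv), THF, −78 → −30 °C; then I2 (1.05 equiv), −78 °C; aq. Na2S2O3
Reagents that add atoms: iodine, II
Why: Base-induced fragmentation of a 2,3-epoxy chloride to a propargylic alcohol: lithiation at CH2Cl opens the epoxide at its secondary C–O bond, loss of HCl and deprotonation give 11 with the tertiary C–O bond and its S configuration intact, and iodine then iodinates the alkynide carbon.

**Step 8**
Reactants: 12 (3S)-1-iodo-3-methyl-5-[(1S,2R)-1,2,3-trimethylcyclohex-3-en-1-yl]pent-1-yn-3-ol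
Product: 13 (1Z,3S)-1-iodo-3-methyl-5-[(1S,2R)-1,2,3-trimethylcyclohex-3-en-1-yl]pent-1-en-3-ol
Conditions: 2-nitrobenzenesulfonohydrazide, Et3N, THF–i-PrOH, rt
Reagents that add atoms: none
Why: Diimide reduction: concerted syn transfer of two hydrogens to the iodoalkyne gives the Z iodoalkene, and diimide neither cleaves the C–I bond nor reduces the trisubstituted ring alkene at a useful rate.

**Step 9**
Reactants: 13 (1Z,3S)-1-iodo-3-methyl-5-[(1S,2R)-1,2,3-trimethylcyclohex-3-en-1-yl]pent-1-en-3-ol; 14 (2-hydroxy-3-methoxyphenyl)boronic acid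
Product: 15 2-{(1Z,3S)-3-hydroxy-3-methyl-5-[(1S,2R)-1,2,3-trimethylcyclohex-3-en-1-yl]pent-1-en-1-yl}-6-methoxyphenol
Conditions: Pd(PPh3)4 (5 mol%), K3PO4, THF–H2O, 40 °C
Reagents that add atoms: none
Why: Suzuki–Miyaura coupling proceeds with retention at the alkenyl carbon, so the Z geometry is kept, and the basic medium leaves the tertiary allylic alcohol un-ionised and lets the phenol go unprotected.

**Step 10**
Reactants: 15 2-{(1Z,3S)-3-hydroxy-3-methyl-5-[(1S,2R)-1,2,3-trimethylcyclohex-3-en-1-yl]pent-1-en-1-yl}-6-methoxyphenol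
Product: 18 (2S)-6-methoxy-2-methyl-2-{2-[(1S,2R)-1,2,3-trimethylcyclohex-3-en-1-yl]ethyl}-2H-chromene-5,8-dione, via methoxyquinone 16 (not isolated), via chromene hydroquinone 17 (not isolated)
Conditions: (KSO3)2NO (Fremy's salt, 5 equiv), KH2PO4–Na2HPO4 buffer (pH 7), acetone–H2O, 0 °C → rt
Reagents that add atoms: Fremy's salt (dipotassium nitrosodisulfonate), [K+].[K+].[O]N(S(=O)(=O)[O-])S(=O)(=O)[O-]
Why: Proposed new method: a Teuber oxidation (phenoxyl radical, coupling of a second nitrosodisulfonate radical at the free para carbon, loss of imidodisulfonate) should turn the arene of 15 into methoxy-p-quinone 16, in which the hydroxyl held by the Z olefin adds to C8a by 6-endo-trig oxa-Michael addition to close the pyran; enolisation gives hydroquinone 17, and two more equivalents of the same oxidant restore the quinone. The closest known reactions are the Fremy's salt oxidation of 2-methoxy-6-alkylphenols to 2-methoxy-6-alkyl-p-benzoquinones, the addition of amines, thiols and (with Lewis acid) alcohols to methoxy-p-quinones at this same position followed by reoxidation, and the ring closure of aminoalkyl quinones made in situ with this oxidant; the one-pot union with a tertiary alcohol as the nucleophile has not been shown. No stereocentre is formed: C2 arrives as S and keeps all four bonds, because the new bond is O1–C8a and not O1–C2, and the buffered neutral medium offers no route to an allyl cation. The step needs para- and not ortho-oxidation of the phenol (the para CH is free, both ortho carbons are substituted) and attack at C8a and not at C7 or the C5 carbonyl carbon: the 6-methoxy group deactivates C7 and C8=O, the tether cannot reach C7, and hemiketal formation at C5 is reversible whereas addition at C8a is made irreversible by aromatisation and reoxidation.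

**Compound list**
1 | methacrolein (2-methylprop-2-enal) | CC(=C)C=O | starting material
2 | (3E)-3-methylpenta-1,3-diene | C=C/C(C)=C/C | starting material
3 | (1R,2S)-1,2,3-trimethylcyclohex-3-ene-1-carbaldehyde | O=C[C@]1(C)CCC=C(C)[C@@H]1C | intermediate
4 | (5S,6S)-5-ethenyl-1,5,6-trimethylcyclohex-1-ene | C=C[C@]1(C)CCC=C(C)[C@@H]1C | intermediate
5 | but-2-yn-1-ol | CC#CCO | starting material
6 | (2Z)-3-iodobut-2-en-1-ol | C/C(I)=C/CO | intermediate
7 | 9-{2-[(1R,2R)-1,2,3-trimethylcyclohex-3-en-1-yl]ethyl}-9-borabicyclo[3.3.1]nonane | B1(C2CCCC1CCC2)CC[C@]3(C)CCC=C(C)[C@@H]3C | intermediate (not isolated)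
8 | (2Z)-3-methyl-5-[(1S,2R)-1,2,3-trimethylcyclohex-3-en-1-yl]pent-2-en-1-ol | C/C(=C/CO)CC[C@]1(C)CCC=C(C)[C@@H]1C | intermediate
9 | [(2R,3S)-3-methyl-3-{2-[(1S,2R)-1,2,3-trimethylcyclohex-3-en-1-yl]ethyl}oxiran-2-yl]methanol | OC[C@H]1O[C@@]1(C)CC[C@]2(C)CCC=C(C)[C@@H]2C | intermediate
10 | (2S,3S)-3-(chloromethyl)-2-methyl-2-{2-[(1S,2R)-1,2,3-trimethylcyclohex-3-en-1-yl]ethyl}oxirane | ClC[C@H]1O[C@@]1(C)CC[C@]2(C)CCC=C(C)[C@@H]2C | intermediate
11 | lithium (3S)-1-lithio-3-methyl-5-[(1S,2R)-1,2,3-trimethylcyclohex-3-en-1-yl]pent-1-yn-3-olate | [Li]C#C[C@@](C)(O[Li])CC[C@]1(C)CCC=C(C)[C@@H]1C | intermediate (not isolated)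
12 | (3S)-1-iodo-3-methyl-5-[(1S,2R)-1,2,3-trimethylcyclohex-3-en-1-yl]pent-1-yn-3-ol | IC#C[C@@](C)(O)CC[C@]1(C)CCC=C(C)[C@@H]1C | intermediate
13 | (1Z,3S)-1-iodo-3-methyl-5-[(1S,2R)-1,2,3-trimethylcyclohex-3-en-1-yl]pent-1-en-3-ol | I/C=C\[C@@](C)(O)CC[C@]1(C)CCC=C(C)[C@@H]1C | intermediate
14 | (2-hydroxy-3-methoxyphenyl)boronic acid | COc1cccc(B(O)O)c1O | starting material
15 | 2-{(1Z,3S)-3-hydroxy-3-methyl-5-[(1S,2R)-1,2,3-trimethylcyclohex-3-en-1-yl]pent-1-en-1-yl}-6-methoxyphenol | COc1cccc(/C=C\[C@@](C)(O)CC[C@]2(C)CCC=C(C)[C@@H]2C)c1O | intermediate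
16 | 2-{(1Z,3S)-3-hydroxy-3-methyl-5-[(1S,2R)-1,2,3-trimethylcyclohex-3-en-1-yl]pent-1-en-1-yl}-6-methoxycyclohexa-2,5-diene-1,4-dione | COC1=CC(=O)C=C(/C=C\[C@@](C)(O)CC[C@]2(C)CCC=C(C)[C@@H]2C)C1=O | intermediate (not isolated)
17 | (2S)-6-methoxy-2-methyl-2-{2-[(1S,2R)-1,2,3-trimethylcyclohex-3-en-1-yl]ethyl}-2H-chromene-5,8-diol | COc1cc(O)c2c(C=C[C@](C)(CC[C@]3(C)CCC=C(C)[C@@H]3C)O2)c1O | intermediate (not isolated)
18 | (2S)-6-methoxy-2-methyl-2-{2-[(1S,2R)-1,2,3-trimethylcyclohex-3-en-1-yl]ethyl}-2H-chromene-5,8-dione | COC1=CC(=O)C2=C(C=C[C@](C)(CC[C@]3(C)CCC=C(C)[C@@H]3C)O2)C1=O | target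

**Step count**
Total: 10 steps. Longest linear sequence: 9 steps (1, 2, 4, 5, 6, 7, 8, 9, 10); step 3 is a one-step side branch.

**Steps most likely to fail**

Step 10 (labelled). The tertiary hydroxyl may add too slowly to the quinone under the neutral buffer, so that 16 builds up and is lost to dimerisation or over-oxidation, or radical coupling at the side chain may compete with para-oxidation. The fallback sets out from 13 and comes back at 18, and uses addition–elimination in place of oxidative C–H alkoxylation. Lithiation of commercial 1,2,4,5-tetramethoxybenzene (n-BuLi, THF) and quenching with B(OMe)3 would give (2,3,5,6-tetramethoxyphenyl)boronic acid F1. Suzuki coupling of F1 with 13 (Pd(OAc)2, SPhos, K3PO4) would give (1Z,3S)-3-methyl-1-(2,3,5,6-tetramethoxyphenyl)-5-[(1S,2R)-1,2,3-trimethylcyclohex-3-en-1-yl]pent-1-en-3-ol F2. Oxidative demethylation with (NH4)2Ce(NO3)6 in buffered MeCN–H2O at 0 °C would give 3-{(1Z,3S)-3-hydroxy-3-methyl-5-[(1S,2R)-1,2,3-trimethylcyclohex-3-en-1-yl]pent-1-en-1-yl}-2,5-dimethoxycyclohexa-2,5-diene-1,4-dione F3; either para pair of methoxy groups leads to the same quinone. K2CO3 in MeCN should then close the pyran by intramolecular vinylogous transesterification at the methoxy-bearing carbon next to the side chain, with loss of methanol, to give 18 without any redox event after ring closure.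

Step 1. Face selectivity or the formyl-endo preference may erode with the α-methyl dienophile, and the acid may oligomerise the diene. The fallback sets out from 1 and 2 and comes back at 3, and uses resolution in place of asymmetric catalysis. A Me2AlCl-promoted Diels–Alder reaction would give the racemate, that is 3 together with its enantiomer (1S,2R)-1,2,3-trimethylcyclohex-3-ene-1-carbaldehyde F4. Condensation with (1S,2S)-N,N'-dimethyl-1,2-diphenylethane-1,2-diamine (molecular sieves, Et2O) would give two diastereomeric aminals: (4S,5S)-1,3-dimethyl-4,5-diphenyl-2-[(1R,2S)-1,2,3-trimethylcyclohex-3-en-1-yl]imidazolidine F5 from 3, and (4S,5S)-1,3-dimethyl-4,5-diphenyl-2-[(1S,2R)-1,2,3-trimethylcyclohex-3-en-1-yl]imidazolidine F6 from F4. These should be separable by chromatography, and mild aqueous acid hydrolysis of F5 returns 3.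

Step 9. Protodeboronation of the electron-rich ortho-hydroxy boronic acid may outrun transmetalation, or palladium may isomerise the Z olefin or ionise the allylic alcohol. The fallback sets out from 10 and comes back at 15, and uses alkyne coupling and semi-hydrogenation in place of the vinyl iodide. Treatment of 10 with n-BuLi and an NH4Cl quench would give (3S)-3-methyl-5-[(1S,2R)-1,2,3-trimethylcyclohex-3-en-1-yl]pent-1-yn-3-ol F7. Silylation of commercial 2-bromo-6-methoxyphenol (TBSCl, imidazole) would give (2-bromo-6-methoxyphenoxy)(tert-butyl)dimethylsilane F8. Sonogashira coupling of F7 with F8 (Pd(PhCN)2Cl2, P(t-Bu)3, CuI, HN(i-Pr)2) would give (3S)-1-{2-[(tert-butyldimethylsilyl)oxy]-3-methoxyphenyl}-3-methyl-5-[(1S,2R)-1,2,3-trimethylcyclohex-3-en-1-yl]pent-1-yn-3-ol F9. Semi-hydrogenation over Pd/CaCO3 poisoned with Pb(OAc)2, with quinoline, would give (1Z,3S)-1-{2-[(tert-butyldimethylsilyl)oxy]-3-methoxyphenyl}-3-methyl-5-[(1S,2R)-1,2,3-trimethylcyclohex-3-en-1-yl]pent-1-en-3-ol F10, and Bu4NF in THF at 0 °C would free phenol 15.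

**Further compounds**
F1 | step 10 | (2,3,5,6-tetramethoxyphenyl)boronic acid | COc1cc(OC)c(OC)c(B(O)O)c1OC
F2 | step 10 | (1Z,3S)-3-methyl-1-(2,3,5,6-tetramethoxyphenyl)-5-[(1S,2R)-1,2,3-trimethylcyclohex-3-en-1-yl]pent-1-en-3-ol | COc1cc(OC)c(OC)c(/C=C\[C@@](C)(O)CC[C@]2(C)CCC=C(C)[C@@H]2C)c1OC
F3 | step 10 | 3-{(1Z,3S)-3-hydroxy-3-methyl-5-[(1S,2R)-1,2,3-trimethylcyclohex-3-en-1-yl]pent-1-en-1-yl}-2,5-dimethoxycyclohexa-2,5-diene-1,4-dione | COC1=CC(=O)C(OC)=C(/C=C\[C@@](C)(O)CC[C@]2(C)CCC=C(C)[C@@H]2C)C1=O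
F4 | step 1 | (1S,2R)-1,2,3-trimethylcyclohex-3-ene-1-carbaldehyde | O=C[C@@]1(C)CCC=C(C)[C@H]1C
F5 | step 1 | (4S,5S)-1,3-dimethyl-4,5-diphenyl-2-[(1R,2S)-1,2,3-trimethylcyclohex-3-en-1-yl]imidazolidine | CN1[C@@H](c2ccccc2)[C@H](c2ccccc2)N(C)C1[C@]3(C)CCC=C(C)[C@@H]3C
F6 | step 1 | (4S,5S)-1,3-dimethyl-4,5-diphenyl-2-[(1S,2R)-1,2,3-trimethylcyclohex-3-en-1-yl]imidazolidine | CN1[C@@H](c2ccccc2)[C@H](c2ccccc2)N(C)C1[C@@]3(C)CCC=C(C)[C@H]3C
F7 | step 9 | (3S)-3-methyl-5-[(1S,2R)-1,2,3-trimethylcyclohex-3-en-1-yl]pent-1-yn-3-ol | C#C[C@@](C)(O)CC[C@]1(C)CCC=C(C)[C@@H]1C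
F8 | step 9 | (2-bromo-6-methoxyphenoxy)(tert-butyl)dimethylsilane | COc1cccc(Br)c1O[Si](C)(C)C(C)(C)C
F9 | step 9 | (3S)-1-{2-[(tert-butyldimethylsilyl)oxy]-3-methoxyphenyl}-3-methyl-5-[(1S,2R)-1,2,3-trimethylcyclohex-3-en-1-yl]pent-1-yn-3-ol | COc1cccc(C#C[C@@](C)(O)CC[C@]2(C)CCC=C(C)[C@@H]2C)c1O[Si](C)(C)C(C)(C)C
F10 | step 9 | (1Z,3S)-1-{2-[(tert-butyldimethylsilyl)oxy]-3-methoxyphenyl}-3-methyl-5-[(1S,2R)-1,2,3-trimethylcyclohex-3-en-1-yl]pent-1-en-3-ol | COc1cccc(/C=C\[C@@](C)(O)CC[C@]2(C)CCC=C(C)[C@@H]2C)c1O[Si](C)(C)C(C)(C)C
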